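**Strategy.** Ring A is disconnected at C8–C8a and C4a–C5. The carbons C5–C8, with their 1,3-related oxygens on C5 and C7, come from a 1,1,3-trioxygenated butadiene. The C4a=C8a bond shared by ring A and ring C comes from the C5=C6 bond of a 2-aryl-3-acyloxy-4-pyranone that carries bromine on C5. One silyl triflate-triggered annulation closes ring A, aromatises it and delivers the chelated 5-hydroxyl beside the 7-methyl ether. The precursor is the 5-bromopyranone with ring B in place, benzyl on O3' and acetates on O3 and O4'.

Key step: step 9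

Assumption: the target is delivered as the free tris(hydrogen sulfate) that is drawn; because aryl hydrogen sulfates are hydrolytically sensitive acids, the acid form is generated only in the last operation from its triethylammonium salt, which would be the storage form.

**Step 1**
Reactants: 1 3,4-dihydroxybenzaldehyde
Product: 2 3-hydroxy-4-(methoxymethoxy)benzaldehyde
Conditions: MOMCl (1.05 equiv), K2CO3 (1.1 equiv), acetone, 0 °C to rt
Reagents that add atoms: chloromethyl methyl ether, COCCl
Why: Williamson-type O-alkylation in which the 4-hydroxyl, para to the formyl group and therefore the more acidic phenol, is deprotonated first by one equivalent of weak base and takes up the chloromethyl ether selectively.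

**Step 2**
Reactants: 2 3-hydroxy-4-(methoxymethoxy)benzaldehyde
Product: 3 3-(benzyloxy)-4-(methoxymethoxy)benzaldehyde
Conditions: BnBr, K2CO3, DMF, rt
Reagents that add atoms: benzyl bromide, BrCc1ccccc1
Why: Williamson ether synthesis on the remaining phenol, to which the aldehyde and the acetal-type ether are inert.

**Step 3**
Reactants: 3 3-(benzyloxy)-4-(methoxymethoxy)benzaldehyde; 4 furan
Product: 6 [3-(benzyloxy)-4-(methoxymethoxy)phenyl](furan-2-yl)methanol (racemic), via 2-lithiofuran 5 (not isolated)
Conditions: 4, n-BuLi, THF, −78 to 0 °C; then 3, −78 °C; H2O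
Reagents that add atoms: none
Why: Furan is lithiated at C2 next to the ring oxygen and the heteroaryllithium adds 1,2 to the aldehyde; the carbinol centre forms as a racemate, which is immaterial because it becomes sp2 in step 5.

**Step 4**
Reactants: 6 [3-(benzyloxy)-4-(methoxymethoxy)phenyl](furan-2-yl)methanol
Product: 8 2-[3-(benzyloxy)-4-(methoxymethoxy)phenyl]-6-methoxy-2H-pyran-3(6H)-one (racemic cis/trans acetal mixture), via dimethoxydihydrofuran carbinol 7 (not isolated)
Conditions: NBS (1.05 equiv), NaHCO3, MeOH, −40 °C; then HCO2H, MeOH, rt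
Reagents that add atoms: methanol, CO
Why: Achmatowicz rearrangement in its methanol variant, in which oxidative 2,5-dimethoxylation of the furan (far more nucleophilic than ring B at −40 °C) is followed by acid-catalysed ring expansion through the carbinol oxygen, giving the methyl acetal directly; both sp3 centres are erased in step 5.

**Step 5**
Reactants: 8 2-[3-(benzyloxy)-4-(methoxymethoxy)phenyl]-6-methoxy-2H-pyran-3(6H)-one
Product: 10 2-[3-(benzyloxy)-4-hydroxyphenyl]-3-hydroxy-4H-pyran-4-one, via epoxy ketone 9 (not isolated)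
Conditions: 30% H2O2, NaOH (cat.), MeOH, 0 °C; then 2 M aq. H2SO4, THF, 65 °C
Reagents that add atoms: hydrogen peroxide, OO
Why: Weitz–Scheffer nucleophilic epoxidation of the enone, then the acid-promoted isomerisation of the epoxy ketone to the diosphenol with loss of methanol from C6 (the maltol-type route to 3-hydroxy-4-pyranones); the same hot aqueous acid deliberately hydrolyses the aryl methoxymethyl ether, and the benzyl ether should survive.

**Step 6**
Reactants: 10 2-[3-(benzyloxy)-4-hydroxyphenyl]-3-hydroxy-4H-pyran-4-one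
Product: 11 2-[4-(acetyloxy)-3-(benzyloxy)phenyl]-4-oxo-4H-pyran-3-yl acetate
Conditions: Ac2O, pyridine, DMAP (cat.), CH2Cl2, 0 °C to rt
Reagents that add atoms: acetic anhydride, CC(=O)OC(C)=O
Why: DMAP-catalysed acylation of the phenol and of the enolic 3-hydroxyl; unlike acetal-type ethers, the acetates are not ionised by a silyl triflate (which would release an oxocarbenium ion that consumes the diene), and they make ring B less nucleophilic for step 7 and the pyranone a better acceptor for step 9.

**Step 7**
Reactants: 11 2-[4-(acetyloxy)-3-(benzyloxy)phenyl]-4-oxo-4H-pyran-3-yl acetate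
Product: 12 2-[4-(acetyloxy)-3-(benzyloxy)phenyl]-5-bromo-4-oxo-4H-pyran-3-yl acetate
Conditions: NBS (1.05 equiv), MeCN, 0 °C to rt, dark
Reagents that add atoms: N-bromosuccinimide, O=C1CCC(=O)N1Br
Why: Electrophilic α-bromination of a 4-pyranone (the reaction that gives 3-halo-4-pyranones and 3-halochromones) at C5, the β-carbon of the vinylogous ester O1–C6=C5–C4=O and the only free nucleophilic ring position; ring B is deactivated by the 4'-acetate and the pyranone, so its C6' position, para to the benzyloxy group, should react more slowly.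

**Step 8**
Reactants: 13 methyl (E)-3-methoxybut-2-enoate
Product: 15 (1Z)-1,3-dimethoxy-1-(trimethylsilyloxy)buta-1,3-diene, via lithium dienolate 14 (not isolated)
Conditions: LiN(i-Pr)2 (commercial solution), THF, −78 °C; Me3SiCl, −78 °C to rt; distillation
Reagents that add atoms: chlorotrimethylsilane, C[Si](C)(C)Cl
Why: γ-Deprotonation of the β-methoxy enoate gives the extended dienolate, which is silylated on oxygen to the silyl ketene acetal (the standard preparation of this diene); its double-bond geometry is lost in step 9.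

**Step 9**
Reactants: 12 2-[4-(acetyloxy)-3-(benzyloxy)phenyl]-5-bromo-4-oxo-4H-pyran-3-yl acetate; 15 (1Z)-1,3-dimethoxy-1-(trimethylsilyloxy)buta-1,3-diene
Product: 18 3,4'-diacetoxy-3'-benzyloxy-5-hydroxy-7-methoxyflavone, via silyloxypyrylium triflate 16 (not isolated), via flavone 5-O-trimethylsilyl ether 17 (not isolated)
Conditions: Me3SiOSO2CF3 (1.2 equiv), 2,6-di-tert-butyl-4-methylpyridine (2.5 equiv), CH2Cl2, −78 °C; 15 (2 equiv), −78 °C to rt; then 1 M HCl, THF, 0 °C
Reagents that add atoms: none
Why: Proposed new method: silylation of the C4 carbonyl of 12 gives the 4-silyloxypyrylium ion 16, whose unsubstituted α-carbon (pyranone C6, the future C8a) is attacked by the CH2 terminus of 15 in a vinylogous Mukaiyama–Michael addition that forms C8–C8a; the silyl enol ether so created at C4=C4a then adds to the silyl-activated ester carbon of the new side chain to form C4a–C5, and loss of methoxide as Me3SiOMe, of HBr across C4a–C8a and of a C8 proton aromatises ring A to the silyl ether 17, which the acidic work-up cleaves. The closest known reactions are the Diels–Alder/elimination annulations of this diene with 2-haloquinones and the silyl triflate-promoted additions of silyl enol ethers and silyl ketene acetals to the α-carbon of chromones and 4-pyranones; their combination on a 3-halo-4-pyranone is what is new. Ring A closes in a 6-exo-trig mode (C4a onto the exocyclic activated C=O of C5), so the event is a stepwise formal (4+2) benzannulation. No stereocentre survives, since the sp3 centres formed transiently at C8a and C4a are erased by the elimination. The step needs regioselectivity (C8 to C8a, C5 to C4a); it is secured because C2 is blocked by ring B, C6 is the only free pyrylium α-position and the diene reacts through its terminal CH2, which leaves the ester carbon to close on the brominated carbon. The bromine supplies the oxidation level for aromatisation, ionisation of the ketal with the silyl triflate expels methoxide and not silyloxide so that O5 emerges free after work-up, and the acetates on O3 and O4' neither ionise nor lower the electrophilicity of the pyrylium ion.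

**Step 10**
Reactants: 18 3,4'-diacetoxy-3'-benzyloxy-5-hydroxy-7-methoxyflavone
Product: 19 3'-benzyloxy-3,5,4'-trihydroxy-7-methoxyflavone (3'-O-benzylrhamnetin)
Conditions: NH3 (7 M in MeOH), THF, 0 °C to rt, argon
Reagents that add atoms: none
Why: Ammonolysis of the aryl and enol acetates (nucleophilic acyl substitution) is fast in the cold and leaves the benzyl and methyl ethers alone, and argon keeps the flavonol from base-promoted autoxidation.

**Step 11**
Reactants: 19 3'-benzyloxy-3,5,4'-trihydroxy-7-methoxyflavone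
Product: 20 tris(triethylammonium) 3'-benzyloxy-7-methoxyflavone-3,5,4'-triyl tris(sulfate)
Conditions: SO3·NEt3 (6 equiv per OH), Et3N, MeCN, 100 °C (sealed tube); Sephadex LH-20
Reagents that add atoms: sulfur trioxide–triethylamine complex, CC[N+](CC)(CC)S(=O)(=O)[O-]
Why: O-sulfation of phenols with a sulfur trioxide–amine complex, run with a large excess of reagent and base at 100 °C, the regime in which the hydrogen-bonded 5-hydroxyl of flavonoids is also sulfated, while the benzyl ether keeps O3' free of sulfate.

**Step 12**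
Reactants: 20 tris(triethylammonium) 3'-benzyloxy-7-methoxyflavone-3,5,4'-triyl tris(sulfate)
Product: 22 rhamnetin 3,5,4'-tri-O-sulfate (free tris(hydrogen sulfate)), via debenzylated tris(triethylammonium) salt 21 (not isolated)
Conditions: H2 (1 atm), Pd/C, MeOH/H2O, rt; filtration; Dowex 50WX8 (H+ form), H2O, 0 °C; freeze-drying
Reagents that add atoms: none
Why: Hydrogenolysis of the benzyl aryl ether over Pd/C leaves aryl sulfate salts, the tetrasubstituted C2=C3 bond and the methyl ether untouched, and cation exchange on a sulfonic acid resin in the cold replaces triethylammonium by protons.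

**Compound list**

1 | 3,4-dihydroxybenzaldehyde | O=Cc1ccc(O)c(O)c1 | starting material
2 | 3-hydroxy-4-(methoxymethoxy)benzaldehyde | O=Cc1ccc(OCOC)c(O)c1 | intermediate
3 | 3-(benzyloxy)-4-(methoxymethoxy)benzaldehyde | O=Cc1ccc(OCOC)c(OCc2ccccc2)c1 | intermediate
4 | furan | c1ccoc1 | starting material
5 | 2-lithiofuran | [Li]c1ccco1 | intermediate (not isolated)
6 | [3-(benzyloxy)-4-(methoxymethoxy)phenyl](furan-2-yl)methanol, racemic | OC(c1ccco1)c1ccc(OCOC)c(OCc2ccccc2)c1 | intermediate
7 | [3-(benzyloxy)-4-(methoxymethoxy)phenyl](2,5-dimethoxy-2,5-dihydrofuran-2-yl)methanol, diastereomer mixture | COC1C=CC(OC)(C(O)c2ccc(OCOC)c(OCc3ccccc3)c2)O1 | intermediate (not isolated)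
8 | 2-[3-(benzyloxy)-4-(methoxymethoxy)phenyl]-6-methoxy-2H-pyran-3(6H)-one, racemic cis/trans mixture | COC1C=CC(=O)C(c2ccc(OCOC)c(OCc3ccccc3)c2)O1 | intermediate
9 | 4-[3-(benzyloxy)-4-(methoxymethoxy)phenyl]-2-methoxy-3,7-dioxabicyclo[4.1.0]heptan-5-one (4,5-epoxide of 8), diastereomer mixture | COC1OC(c2ccc(OCOC)c(OCc3ccccc3)c2)C(=O)C2OC12 | intermediate (not isolated)
10 | 2-[3-(benzyloxy)-4-hydroxyphenyl]-3-hydroxy-4H-pyran-4-one | O=c1ccoc(-c2ccc(O)c(OCc3ccccc3)c2)c1O | intermediate
11 | 2-[4-(acetyloxy)-3-(benzyloxy)phenyl]-4-oxo-4H-pyran-3-yl acetate | CC(=O)Oc1ccc(-c2occc(=O)c2OC(C)=O)cc1OCc1ccccc1 | intermediate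
12 | 2-[4-(acetyloxy)-3-(benzyloxy)phenyl]-5-bromo-4-oxo-4H-pyran-3-yl acetate | CC(=O)Oc1ccc(-c2occ(Br)c(=O)c2OC(C)=O)cc1OCc1ccccc1 | intermediate
13 | methyl (E)-3-methoxybut-2-enoate | CO/C(C)=C/C(=O)OC | starting material
14 | lithium (1E)-1,3-dimethoxybuta-1,3-dien-1-olate | C=C(OC)/C=C(/OC)O[Li] | intermediate (not isolated)
15 | (1Z)-1,3-dimethoxy-1-(trimethylsilyloxy)buta-1,3-diene (silyloxy group cis to C3) | C=C(OC)/C=C(/OC)O[Si](C)(C)C | intermediate
16 | 3-(acetyloxy)-2-[4-(acetyloxy)-3-(benzyloxy)phenyl]-5-bromo-4-(trimethylsilyloxy)pyrylium trifluoromethanesulfonate | CC(=O)Oc1ccc(-c2[o+]cc(Br)c(O[Si](C)(C)C)c2OC(C)=O)cc1OCc1ccccc1.[O-]S(=O)(=O)C(F)(F)F | intermediate (not isolated)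
17 | 3,4'-diacetoxy-3'-benzyloxy-7-methoxy-5-(trimethylsilyloxy)flavone | COc1cc(O[Si](C)(C)C)c2c(=O)c(OC(C)=O)c(-c3ccc(OC(C)=O)c(OCc4ccccc4)c3)oc2c1 | intermediate (not isolated)
18 | 3,4'-diacetoxy-3'-benzyloxy-5-hydroxy-7-methoxyflavone | COc1cc(O)c2c(=O)c(OC(C)=O)c(-c3ccc(OC(C)=O)c(OCc4ccccc4)c3)oc2c1 | intermediate
19 | 3'-benzyloxy-3,5,4'-trihydroxy-7-methoxyflavone | COc1cc(O)c2c(=O)c(O)c(-c3ccc(O)c(OCc4ccccc4)c3)oc2c1 | intermediate
20 | tris(triethylammonium) 3'-benzyloxy-7-methoxyflavone-3,5,4'-triyl tris(sulfate) | CC[NH+](CC)CC.CC[NH+](CC)CC.CC[NH+](CC)CC.COc1cc(OS(=O)(=O)[O-])c2c(=O)c(OS(=O)(=O)[O-])c(-c3ccc(OS(=O)(=O)[O-])c(OCc4ccccc4)c3)oc2c1 | intermediate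
21 | tris(triethylammonium) 3'-hydroxy-7-methoxyflavone-3,5,4'-triyl tris(sulfate) | CC[NH+](CC)CC.CC[NH+](CC)CC.CC[NH+](CC)CC.COc1cc(OS(=O)(=O)[O-])c2c(=O)c(OS(=O)(=O)[O-])c(-c3ccc(OS(=O)(=O)[O-])c(O)c3)oc2c1 | intermediate (not isolated)
22 | rhamnetin 3,5,4'-tri-O-sulfate | COc1cc(OS(=O)(=O)O)c2c(=O)c(OS(=O)(=O)O)c(-c3ccc(OS(=O)(=O)O)c(O)c3)oc2c1 | target

**Step count and risk**

Total: 12 steps. Longest linear sequence: 11 steps (steps 1–7 and 9–12, from 1); step 8 is a one-step branch.

Steps most likely to fail:

1. Step 9 (Proposed new method). What may go wrong: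
   - the pyranone may be too weakly activated and the diene lost to silyl transfer or hydrolysis;
   - the reaction may stop after the first C–C bond, with the open-chain ester failing to close on the brominated carbon;
   - the adduct may ring-open (retro-oxa-Michael or electrocyclic opening of the 2H-pyran);
   - bromine may be lost as a positive-halogen species instead of as HBr.

   Fallback by known chemistry, setting out from 3 and returning at 19. Commercial 1-(2,6-dihydroxy-4-methoxyphenyl)ethan-1-one is mono-protected (MOMCl, K2CO3, acetone; the second hydroxyl stays hydrogen-bonded to the ketone) to 1-[2-hydroxy-4-methoxy-6-(methoxymethoxy)phenyl]ethan-1-one F1. Claisen–Schmidt condensation of this ketone with 3 (KOH, EtOH, rt) should give (E)-3-[3-(benzyloxy)-4-(methoxymethoxy)phenyl]-1-[2-hydroxy-4-methoxy-6-(methoxymethoxy)phenyl]prop-2-en-1-one F2. Algar–Flynn–Oyamada oxidation (30% H2O2, NaOH, MeOH, 0 °C) should close and hydroxylate ring C to 2-[3-(benzyloxy)-4-(methoxymethoxy)phenyl]-3-hydroxy-7-methoxy-5-(methoxymethoxy)-4H-chromen-4-one F3; aurone formation is the known side path of 6'-oxygenated chalcones. HCl in MeOH at 50 °C removes both methoxymethyl groups and gives 19, so steps 4–10 are bypassed.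

2. Step 7. What may go wrong: competing electrophilic bromination of ring B at C6' (para to the benzyloxy group), or over-bromination, which would give mixtures that are hard to separate.

   Fallback setting out from 11 and returning at 12, replacing electrophilic attack by deprotonative metalation. The C5–H bond next to the C4 carbonyl is zincated with TMPZnCl·LiCl (2,2,6,6-tetramethylpiperidinylzinc chloride–lithium chloride, THF, −30 to 0 °C, no added Lewis acid), the carbonyl-directed zincation known for chromones and 4-pyranones and tolerant of esters. This should give the chlorozinc derivative 2-[4-(acetyloxy)-3-(benzyloxy)phenyl]-5-(chlorozincio)-4-oxo-4H-pyran-3-yl acetate F4, which is quenched with Br2 at −30 °C to give 12; ring B is not touched because it has no comparably acidic C–H bond.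

3. Step 11. What may go wrong: incomplete sulfation of the hydrogen-bonded 5-hydroxyl, or loss of that sulfate during isolation of the polyanionic salt.

   Fallback setting out from 19 and returning at 22 through neutral, chromatographable sulfate diesters.
   - Compound 19 is treated with 2,2,2-trichloroethyl chlorosulfate (Et3N, DMAP, THF, 0 °C to rt) to give the tris(2,2,2-trichloroethyl sulfate) of 3'-O-benzylrhamnetin F5.
   - Zn and HCO2NH4 in MeOH cleave the three trichloroethyl groups by reductive elimination to triammonium 3'-benzyloxy-7-methoxyflavone-3,5,4'-triyl tris(sulfate) F6.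
   - Hydrogenolysis (H2, Pd/C, MeOH/H2O) gives triammonium 3'-hydroxy-7-methoxyflavone-3,5,4'-triyl tris(sulfate) F7.
   - The same cold H+ resin exchange as in step 12 then gives 22.

**Further compounds**

F1 | step 9 | 1-[2-hydroxy-4-methoxy-6-(methoxymethoxy)phenyl]ethan-1-one | COCOc1cc(OC)cc(O)c1C(C)=O
F2 | step 9 | (E)-3-[3-(benzyloxy)-4-(methoxymethoxy)phenyl]-1-[2-hydroxy-4-methoxy-6-(methoxymethoxy)phenyl]prop-2-en-1-one | COCOc1cc(OC)cc(O)c1C(=O)/C=C/c1ccc(OCOC)c(OCc2ccccc2)c1
F3 | step 9 | 2-[3-(benzyloxy)-4-(methoxymethoxy)phenyl]-3-hydroxy-7-methoxy-5-(methoxymethoxy)-4H-chromen-4-one | COCOc1cc(OC)cc2oc(-c3ccc(OCOC)c(OCc4ccccc4)c3)c(O)c(=O)c12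
F4 | step 7 | 2-[4-(acetyloxy)-3-(benzyloxy)phenyl]-5-(chlorozincio)-4-oxo-4H-pyran-3-yl acetate | CC(=O)Oc1ccc(-c2occ([Zn]Cl)c(=O)c2OC(C)=O)cc1OCc1ccccc1
F5 | step 11 | 3'-benzyloxy-7-methoxyflavone-3,5,4'-triyl tris(2,2,2-trichloroethyl sulfate) | COc1cc(OS(=O)(=O)OCC(Cl)(Cl)Cl)c2c(=O)c(OS(=O)(=O)OCC(Cl)(Cl)Cl)c(-c3ccc(OS(=O)(=O)OCC(Cl)(Cl)Cl)c(OCc4ccccc4)c3)oc2c1
F6 | step 11 | triammonium 3'-benzyloxy-7-methoxyflavone-3,5,4'-triyl tris(sulfate) | [NH4+].[NH4+].[NH4+].COc1cc(OS(=O)(=O)[O-])c2c(=O)c(OS(=O)(=O)[O-])c(-c3ccc(OS(=O)(=O)[O-])c(OCc4ccccc4)c3)oc2c1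
F7 | step 11 | triammonium 3'-hydroxy-7-methoxyflavone-3,5,4'-triyl tris(sulfate) | [NH4+].[NH4+].[NH4+].COc1cc(OS(=O)(=O)[O-])c2c(=O)c(OS(=O)(=O)[O-])c(-c3ccc(OS(=O)(=O)[O-])c(O)c3)oc2c1
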